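**Assumption:** the stereodescriptor in the SMILES corresponds to (2S) (CIP order O1 > aryl > C3 > H), and the one-pot Ir borylation/oxidation is counted as one step.

## Retrosynthetic overview

1. Target 20 ⇐ tris-MOM flavanone 19 by a final mild acidic deprotection.
2. C2–aryl bond of 19 ⇐ Rh/chiral-diene asymmetric 1,4-addition of B-ring boronic acid 18 to A/C-ring chromone 11; this joins the two halves and sets C2.
3. Chromone 11 ⇐ salicylaldehyde 8 (ethynyl addition, oxidation, 6-endo closure) ⇐ ortho-formylation of 2-prenylphenol 7 ⇐ Claisen rearrangement of tert-prenyl ether 6 ⇐ 3,5-bis(MOMO)phenol 3 ⇐ resorcinol by Ir C–H borylation/oxidation.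
4. Boronic acid 18 ⇐ directed ortho-lithiation/borylation of 17 ⇐ Wittig, DIBAL, Pd α-arylation of isobutyronitrile with MOM-protected 4-bromophenol.
5. Ring order: A ring is resorcinol and B ring is 4-bromophenol (both bought); the pyranone C ring is closed on A before the coupling; no ring is formed after it.

## Route

**Step 1**
Reactants: 1 resorcinol
Product: 2 1,3-bis(methoxymethoxy)benzene
Conditions: MOMCl (2.5 eq), i-Pr2NEt, CH2Cl2, 0 °C → rt
Reagents that add atoms: chloromethyl methyl ether, COCCl
Why: Standard phenol O-alkylation (acetal protection); MOM later survives base, organometallics and heat.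

**Step 2**
Reactants: 2
Product: 3 3,5-bis(methoxymethoxy)phenol
Conditions: [Ir(OMe)(cod)]2 (1.5 mol%), dtbpy (3 mol%), B2pin2, THF, 80 °C; then 30% H2O2, aq NaOH, 0 °C → rt (one pot)
Reagents that add atoms: hydrogen peroxide, OO (B2pin2 gives only the transient ArBpin)
Why: Sterically controlled Ir-catalysed C–H borylation occurs only at C5, the one C–H not ortho to an OMOM group, and oxidative C–B → C–O cleavage gives the single free phenol.

**Step 3**
Reactants: 4 2-methylbut-3-en-2-ol
Product: 5 methyl 2-methylbut-3-en-2-yl carbonate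
Conditions: n-BuLi, THF, −78 °C; ClCO2Me, −78 → 0 °C
Reagents that add atoms: methyl chloroformate, COC(=O)Cl
Why: Acylation of the lithium alkoxide gives the tertiary allylic carbonate needed for Pd ionisation.

**Step 4**
Reactants: 3 and 5
Product: 6 1,3-bis(methoxymethoxy)-5-[(2-methylbut-3-en-2-yl)oxy]benzene
Conditions: Pd(PPh3)4 (3 mol%), THF, 0 °C → rt, short reaction time
Reagents that add atoms: none
Why: Tsuji–Trost O-allylation; decarboxylative ionisation gives a 1,1-dimethyl-π-allyl-Pd/phenoxide pair, and the phenoxide attacks the more substituted terminus under kinetic control to give the tertiary ether.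

**Step 5**
Reactants: 6
Product: 7 3,5-bis(methoxymethoxy)-2-(3-methylbut-2-en-1-yl)phenol
Conditions: PhNEt2, 120 °C (base-washed glassware)
Reagents that add atoms: none
Why: Aromatic Claisen [3,3] rearrangement of the 1,1-dimethylallyl ether delivers a normal prenyl group to one of the two equivalent ortho carbons and re-aromatises to the phenol.

**Step 6**
Reactants: 7
Product: 8 2-hydroxy-4,6-bis(methoxymethoxy)-3-(3-methylbut-2-en-1-yl)benzaldehyde
Conditions: MgCl2, Et3N, (CH2O)n, MeCN, reflux
Reagents that add atoms: paraformaldehyde (formaldehyde), C=O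
Why: Casnati–Skattebøl Mg-phenoxide-directed formylation goes only to the single free ortho position, so the one free OH is now flanked by prenyl and CHO (future O1 with prenyl at C8).

**Step 7**
Reactants: 8
Product: 9 1-[2-hydroxy-4,6-bis(methoxymethoxy)-3-(3-methylbut-2-en-1-yl)phenyl]prop-2-yn-1-ol (racemic, used crude)
Conditions: HC≡CMgBr (3.5 eq), THF, 0 °C → rt; sat. NH4Cl, 0 °C
Reagents that add atoms: ethynylmagnesium bromide, C#C[Mg]Br
Why: Grignard 1,2-addition to the aldehyde after phenoxide formation; the carbinol stereocentre is irrelevant because it is oxidised next.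

**Step 8**
Reactants: 9
Product: 10 1-[2-hydroxy-4,6-bis(methoxymethoxy)-3-(3-methylbut-2-en-1-yl)phenyl]prop-2-yn-1-one
Conditions: activated MnO2 (15 eq), CH2Cl2, rt
Reagents that add atoms: none
Why: MnO2 selectively oxidises the benzylic/propargylic alcohol and leaves the phenol, prenyl alkene and MOM ethers untouched.

**Step 9**
Reactants: 10
Product: 11 5,7-bis(methoxymethoxy)-8-(3-methylbut-2-en-1-yl)-4H-chromen-4-one
Conditions: Et2NH (1.5 eq), EtOH, rt; then AcOH, 50 °C
Reagents that add atoms: none
Why: Amine conjugate addition to the terminal ynone gives an enaminone, which the ortho phenol closes by 6-endo addition–elimination to the chromone, avoiding 5-exo closure.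

**Step 10**
Reactants: 12 4-bromophenol
Product: 13 1-bromo-4-(methoxymethoxy)benzene
Conditions: MOMCl, i-Pr2NEt, CH2Cl2, 0 °C → rt
Reagents that add atoms: chloromethyl methyl ether, COCCl
Why: Phenol protection that later serves as the ortho-directing group.

**Step 11**
Reactants: 13 and 14 isobutyronitrile
Product: 15 2-[4-(methoxymethoxy)phenyl]-2-methylpropanenitrile
Conditions: Pd(OAc)2 (2 mol%), rac-BINAP (2.4 mol%), NaHMDS (1.3 eq), toluene, 100 °C
Reagents that add atoms: none
Why: Pd-catalysed α-arylation of a secondary nitrile anion forms the aryl-bearing quaternary carbon directly.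

**Step 12**
Reactants: 15
Product: 16 2-[4-(methoxymethoxy)phenyl]-2-methylpropanal
Conditions: DIBAL-H (1.3 eq), toluene, −78 → 0 °C; 10% aq citric acid, 0 °C
Reagents that add atoms: water, O
Why: DIBAL stops at the N-aluminoimine, which hydrolyses on mild acidic work-up to the non-enolisable aldehyde.

**Step 13**
Reactants: 16
Product: 17 1-(methoxymethoxy)-4-(2-methylbut-3-en-2-yl)benzene
Conditions: Ph3PCH3Br, KOt-Bu, THF, 0 °C → rt
Reagents that add atoms: methyltriphenylphosphonium bromide, C[P+](c1ccccc1)(c1ccccc1)c1ccccc1.[Br-]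
Why: Wittig methylenation of the hindered aldehyde completes the 1,1-dimethylallyl group.

**Step 14**
Reactants: 17
Product: 18 [2-(methoxymethoxy)-5-(2-methylbut-3-en-2-yl)phenyl]boronic acid
Conditions: n-BuLi, TMEDA, Et2O, 0 °C; B(Oi-Pr)3, −78 °C → rt; aq NH4Cl
Reagents that add atoms: triisopropyl borate, CC(C)OB(OC(C)C)OC(C)C; water, O
Why: MOM-directed ortho-lithiation (the side chain has no acidic allylic or benzylic H) followed by borate quench and hydrolysis gives the boronic acid.

**Step 15**
Reactants: 11 and 18 (2.5 eq)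
Product: 19 (2S)-5,7-bis(methoxymethoxy)-2-[2-(methoxymethoxy)-5-(2-methylbut-3-en-2-yl)phenyl]-8-(3-methylbut-2-en-1-yl)-2,3-dihydro-4H-chromen-4-one
Conditions: [RhCl(C2H4)2]2 (2.5 mol%), (1S,4S)-2,5-diphenylbicyclo[2.2.2]octa-2,5-diene (5.5 mol%), aq KOH (0.5 eq), dioxane/H2O 10:1, 40 °C
Reagents that add atoms: none
Why: Hayashi–Miyaura asymmetric 1,4-addition; the aryl–Rh(diene) species inserts the chromone C2=C3 on one face and the oxa-π-allyl is protonated by water, with the (S,S)-diene chosen as the enantiomer that gives (S)-β-aryl ketones from cyclic enones, which maps to 2S here (to be confirmed by chiral HPLC and CD, using the antipodal ligand if the sense is reversed).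

**Step 16**
Reactants: 19
Product: 20 (2S)-5,7-dihydroxy-2-[2-hydroxy-5-(2-methylbut-3-en-2-yl)phenyl]-8-(3-methylbut-2-en-1-yl)-2,3-dihydro-4H-chromen-4-one (target)
Conditions: 3 M aq HCl/MeOH (1:5), rt → 40 °C, monitored and stopped at full conversion
Reagents that add atoms: none
Why: Acetal hydrolysis removes all three MOM groups under conditions mild enough to leave the prenyl and 1,1-dimethylallyl alkenes and the C2 stereocentre intact (no base, so no retro-oxa-Michael).

## Compound list

1 | resorcinol | Oc1cccc(O)c1 | starting material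
2 | 1,3-bis(methoxymethoxy)benzene | COCOc1cccc(OCOC)c1 | intermediate
3 | 3,5-bis(methoxymethoxy)phenol | COCOc1cc(O)cc(OCOC)c1 | intermediate
4 | 2-methylbut-3-en-2-ol | C=CC(C)(C)O | starting material
5 | methyl 2-methylbut-3-en-2-yl carbonate | COC(=O)OC(C)(C)C=C | intermediate
6 | 1,3-bis(methoxymethoxy)-5-[(2-methylbut-3-en-2-yl)oxy]benzene | C=CC(C)(C)Oc1cc(OCOC)cc(OCOC)c1 | intermediate
7 | 3,5-bis(methoxymethoxy)-2-(3-methylbut-2-en-1-yl)phenol | CC(C)=CCc1c(O)cc(OCOC)cc1OCOC | intermediate
8 | 2-hydroxy-4,6-bis(methoxymethoxy)-3-(3-methylbut-2-en-1-yl)benzaldehyde | O=Cc1c(O)c(CC=C(C)C)c(OCOC)cc1OCOC | intermediate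
9 | 1-[2-hydroxy-4,6-bis(methoxymethoxy)-3-(3-methylbut-2-en-1-yl)phenyl]prop-2-yn-1-ol (racemic) | C#CC(O)c1c(O)c(CC=C(C)C)c(OCOC)cc1OCOC | intermediate
10 | 1-[2-hydroxy-4,6-bis(methoxymethoxy)-3-(3-methylbut-2-en-1-yl)phenyl]prop-2-yn-1-one | C#CC(=O)c1c(O)c(CC=C(C)C)c(OCOC)cc1OCOC | intermediate
11 | 5,7-bis(methoxymethoxy)-8-(3-methylbut-2-en-1-yl)-4H-chromen-4-one | O=c1ccoc2c(CC=C(C)C)c(OCOC)cc(OCOC)c12 | intermediate
12 | 4-bromophenol | Oc1ccc(Br)cc1 | starting material
13 | 1-bromo-4-(methoxymethoxy)benzene | COCOc1ccc(Br)cc1 | intermediate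
14 | isobutyronitrile | CC(C)C#N | starting material
15 | 2-[4-(methoxymethoxy)phenyl]-2-methylpropanenitrile | COCOc1ccc(cc1)C(C)(C)C#N | intermediate
16 | 2-[4-(methoxymethoxy)phenyl]-2-methylpropanal | COCOc1ccc(cc1)C(C)(C)C=O | intermediate
17 | 1-(methoxymethoxy)-4-(2-methylbut-3-en-2-yl)benzene | COCOc1ccc(cc1)C(C)(C)C=C | intermediate
18 | [2-(methoxymethoxy)-5-(2-methylbut-3-en-2-yl)phenyl]boronic acid | COCOc1ccc(cc1B(O)O)C(C)(C)C=C | intermediate
19 | (2S)-5,7-bis(methoxymethoxy)-2-[2-(methoxymethoxy)-5-(2-methylbut-3-en-2-yl)phenyl]-8-(3-methylbut-2-en-1-yl)chroman-4-one | C=CC(C)(C)c1ccc(OCOC)c([C@@H]2CC(=O)c3c(OCOC)cc(OCOC)c(CC=C(C)C)c3O2)c1 | intermediate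
20 | (2S)-5,7-dihydroxy-2-[2-hydroxy-5-(2-methylbut-3-en-2-yl)phenyl]-8-(3-methylbut-2-en-1-yl)chroman-4-one | C=CC(C)(C)c1ccc(O)c([C@@H]2CC(=O)c3c(O)cc(O)c(CC=C(C)C)c3O2)c1 | target

## Summary

Total step count: 16.

Longest linear sequence: 10 steps (1, 2, 4, 5, 6, 7, 8, 9, 15, 16). The side branches are step 3 (one step) and steps 10–14 (five steps).

Steps most likely to fail:

1. **Step 15 (Rh asymmetric 1,4-addition).** The ortho-alkoxy boronic acid is hindered and prone to protodeboronation, the 5,7-dialkoxychromone is electron-rich, and β-oxygen elimination from the Rh enolate (ring opening to chalcone) would erode ee. Fallback: form ring C after the coupling. Convert 8 to the methyl ketone (MeMgBr, then MnO2), formylate 17 (n-BuLi/TMEDA, DMF), join them by Claisen–Schmidt condensation, and close the 2′-hydroxychalcone by a cinchona–thiourea-catalysed enantioselective oxa-Michael reaction, upgrading ee by recrystallisation.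

2. **Step 7 (ethynyl addition to the free salicylaldehyde).** The magnesium phenoxide aldehyde is deactivated, and carbinol 9 is an electron-rich o-hydroxybenzylic alcohol that can ionise to an o-quinone methide. Fallback: mask the phenol of 8 as a TBS ether before the acetylide addition and oxidation, then release the phenoxide with TBAF so that desilylation triggers the 6-endo closure to 11 directly (one extra step).

3. **Step 16 (triple MOM removal).** Acid can cyclise the 8-prenyl group onto the 7-OH (chroman formation), hydrate the alkenes, or partly racemise C2 through the chalcone. Fallback: redesign the protection. Carry all three phenols as SEM ethers (SEMCl in steps 1 and 10; SEM also directs the ortho-lithiation in step 14) and remove them at the end with MgBr2·OEt2 in Et2O/MeNO2, avoiding protic acid. SEM stability to the MgCl2 formylation in step 6 would need checking.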